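We ask first how slow this flask is, for a mean rate taken up to the first reading stands in for the opening rate where the rise is still straight by then.

| flask | starting material | partner | target | time |
|---|---|---|---|---|
| ochre | 0.600 M | 0.480 M |  |  |
| amber | 0.240 M | 0.120 M |  |  |
| violet | 0.600 M | 0.480 M | 0.180 M |  |
| green | 0.900 M | 0.480 M |  |  |
| red | 0.600 M | 0.480 M |  | 100 min |

| run | time / min | [target] / M |
|---|---|---|
| ochre run | 2.8 | 0.189 |
| ochre run | 5.7 | 0.248 |
| ochre run | 8.5 | 0.273 |
| ochre run | 11 | 0.281 |
| ochre run | 14 | 0.284 |
| ochre run | 17 | 0.296 |
| amber run | 2.8 | 0.030 |
| amber run | 5.7 | 0.058 |
| amber run | 8.5 | 0.065 |
| amber run | 11 | 0.067 |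
| amber run | 14 | 0.078 |
| amber run | 17 | 0.083 |
| violet run | 2.8 | 0.379 |
| violet run | 5.7 | 0.425 |
| violet run | 8.5 | 0.448 |
| violet run | 11 | 0.460 |
| violet run | 14 | 0.468 |
| violet run | 17 | 0.462 |
| green run | 2.8 | 0.239 |
| green run | 5.7 | 0.293 |
| green run | 8.5 | 0.318 |
| green run | 11 | 0.326 |
| green run | 14 | 0.340 |
| green run | 17 | 0.345 |

(readings scatter by 0.005 M)

- how the opening rate goes with [partner] round the charge of the ochre run: the exponent of the rate at two percent of starting material gone to target
- how the opening rate goes with [starting material] round the charge of the ochre run: the exponent of the rate at two percent of starting material gone to target (one fixed amount of target, the same in the runs compared)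
- target in the red run at 100 min, as a share of the starting material charged

- Overall: starting material + partner -> target.
- Constant volume, constant temperature.
- What is held in complexes is read along with the free species.
- "The second partner" is partner.
- An order is taken over about fifteen percent of the charge, up and down.

In the ochre run the target stands at 0.189 M at the first reading, 2.8 min, and at 0.296 M at the last, so the first reading already shows 63.9% of the last. Two times therefore matter, the time of that first reading and the time over which the rise bends. As our own working shape we let the target climb along a hyperbola towards its last reading, which is rough but needs one reading and the last. For ochre that gives 1.59 min, and this is the half-rise time, the time a run takes to make half of its last reading of target.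

The opening rate is then the last reading over the half-rise time, 0.187 M min⁻¹, while the mean rate up to the first reading is 0.0675 M min⁻¹, which is lower, since that reading comes 1.76 half-rise times in.

The green run, richer in starting material, has a half-rise time of 1.24 min, shorter than that of ochre, and so an opening rate of 0.278 M min⁻¹. Between green and ochre we therefore reckon an order in starting material of 0.980. The red run has the ochre charge, so we expect a share near 49.3%.

The forecast differs from us on that order. It gives 0.5 for starting material, “which suggests partial saturation”, with 1 for partner and 54% for the red run.

The simulation gives 1.0 for starting material, 0.78 for partner and 50.2% for the red run.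

    starting material + partner → target (1.008 M⁻¹ min⁻¹)
    starting material + 2 partner → target + partner (0.07320 M⁻² min⁻¹)
    2 partner ⇌ idle reagent dimer, settled at all times (1.140 M⁻¹)
    2 starting material → homo dimer (0.4926 M⁻¹ min⁻¹)

At the asked time the red run stands at 50.2% and not at the 80.0% it reaches without the loss of starting material to homo dimer. By that step alone, the first half-life of starting material is 1.69 min at the ochre charge, beside our half-rise time of 1.59 min, and 1.13 min at the green charge, beside 1.24 min. Carried to the green run, the half-rise times put its opening rate at 1.49 times that of ochre, and the simulation gives a ratio of the two rates, at the same amount of target made, of 1.5.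

(Readings and results are simulated for an exercise, noise included.)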